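**Retrosynthetic overview** (germacranolide numbering: lactone O on C6, ring-fusion C7, ester carbon C8, C10 bears CH2OH (C14), C4=C5 bears CH2OH (C15), C11(=C13)–C12 is the methylene lactone)
1. Target 29 ⇐ C8 methacrylation and desilylation of macrocyclic hydroxy lactone 27.
2. Key step, ring 2 (ten-membered carbocycle, formed last): C7–C8 closure by intramolecular CrCl2 allylation of butenolide allyl bromide/aldehyde 25; this creates the α-methylene lactone, C7 and C8 from the single butenolide stereocentre C6.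
3. Ring 1 (butenolide, formed first): carbonylative lactonisation of a (Z)-iodoalkenol; C6 from asymmetric alkynylation of (Z)-enal 16.
4. (Z)-Enal ⇐ copper-catalysed syn-hydroalkylation of ynoate 12 with a B-alkyl-9-BBN (C3–C4 bond, alkene geometry); C10 ⇐ Evans allylation.

Assumption: (R,R)-ProPhenol is taken to deliver the alkynylzinc to the Re face of enal 16 (giving 6S); if a test run shows the opposite sense, (S,S)-ProPhenol is used with no other change.

**Step 1**
Reactants: 1 methyl 4,4-dimethoxybutanoate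
Product: 2 lithium 4,4-dimethoxybutanoate
Conditions: LiOH·H2O (1.0 equiv), THF/H2O, 0 °C to rt; evaporate, dry
Reagents that add atoms: lithium hydroxide [Li+].[OH-]
Why: Saponification; base leaves the dimethyl acetal untouched and isolating the dry lithium salt avoids any acidic work-up.

**Step 2**
Reactants: 2 lithium 4,4-dimethoxybutanoate; 3 (4R)-4-benzyl-1,3-oxazolidin-2-one
Product: 5 (4R)-4-benzyl-3-(4,4-dimethoxybutanoyl)-1,3-oxazolidin-2-one, via mixed pivalic anhydride 4 (not isolated)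
Conditions: t-BuCOCl, THF, −20 °C; then 3, Et3N, rt
Reagents that add atoms: none
Why: Mixed-anhydride N-acylation: the carboxylate and pivaloyl chloride give the anhydride, which acylates the oxazolidinone at its less hindered carbonyl (LiCl formed in situ assists).

**Step 3**
Reactants: 5 (4R)-4-benzyl-3-(4,4-dimethoxybutanoyl)-1,3-oxazolidin-2-one
Product: 7 (4R)-4-benzyl-3-[(2R)-2-(2,2-dimethoxyethyl)pent-4-enoyl]-1,3-oxazolidin-2-one, via sodium Z-enolate 6 (not isolated)
Conditions: NaN(SiMe3)2, THF, −78 °C; CH2=CHCH2I, −78 to −45 °C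
Reagents that add atoms: allyl iodide C=CCI
Why: Evans asymmetric alkylation: the chelated sodium Z-enolate is allylated on the face away from the benzyl group, which sets C10 (R).

**Step 4**
Reactants: 7 (4R)-4-benzyl-3-[(2R)-2-(2,2-dimethoxyethyl)pent-4-enoyl]-1,3-oxazolidin-2-one
Product: 8 (2R)-2-(2,2-dimethoxyethyl)pent-4-en-1-ol
Conditions: LiBH4, H2O (1 equiv), Et2O, 0 °C
Reagents that add atoms: none
Why: Reductive cleavage of the imide releases the primary alcohol (C14) and the recoverable auxiliary without touching acetal or alkene.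

**Step 5**
Reactants: 8 (2R)-2-(2,2-dimethoxyethyl)pent-4-en-1-ol
Product: 9 tert-butyl{[(2R)-2-(2,2-dimethoxyethyl)pent-4-en-1-yl]oxy}dimethylsilane
Conditions: t-BuMe2SiCl, imidazole, DMF, rt
Reagents that add atoms: tert-butyldimethylsilyl chloride CC(C)(C)[Si](C)(C)Cl
Why: Standard silylation of the primary alcohol.

**Step 6**
Reactants: 10 tert-butyldimethyl(prop-2-yn-1-yloxy)silane
Product: 12 methyl 4-[(tert-butyldimethylsilyl)oxy]but-2-ynoate, via lithium acetylide 11 (not isolated)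
Conditions: n-BuLi, THF, −78 °C; ClCO2Me, −78 to 0 °C
Reagents that add atoms: methyl chloroformate COC(=O)Cl
Why: Deprotonation of the terminal alkyne and C-acylation of the lithium acetylide with the chloroformate.

**Step 7**
Reactants: 9 tert-butyl{[(2R)-2-(2,2-dimethoxyethyl)pent-4-en-1-yl]oxy}dimethylsilane; 12 methyl 4-[(tert-butyldimethylsilyl)oxy]but-2-ynoate
Product: 14 methyl (2Z,7R)-3,7-bis{[(tert-butyldimethylsilyl)oxy]methyl}-9,9-dimethoxynon-2-enoate, via B-alkyl-9-BBN 13 (not isolated)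
Conditions: 9-BBN-H, THF, 60 °C; then 12, CuOAc (10 mol%), P(OPh)3 (20 mol%), t-BuOK (10 mol%), t-BuOH (1.5 equiv), 1,4-dioxane, 25 °C
Reagents that add atoms: none
Why: Brown hydroboration puts boron on the terminal carbon, and copper-catalysed conjugate addition of the alkyl-9-BBN to the ynoate (B-to-Cu transmetalation, syn-carbocupration, protonation of the alkenylcopper with retention) is a formal syn-hydroalkylation, so the new chain is trans to the ester and CH2OTBS cis, which fixes the C4=C5 geometry.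

**Step 8**
Reactants: 14 methyl (2Z,7R)-3,7-bis{[(tert-butyldimethylsilyl)oxy]methyl}-9,9-dimethoxynon-2-enoate
Product: 15 (2Z,7R)-3,7-bis{[(tert-butyldimethylsilyl)oxy]methyl}-9,9-dimethoxynon-2-en-1-ol
Conditions: i-Bu2AlH (2.3 equiv), CH2Cl2, −78 °C; aq. potassium sodium tartrate work-up
Reagents that add atoms: none
Why: 1,2-Reduction of the enoate to the allylic alcohol at low temperature; alkene geometry, silyl ethers and acetal are untouched.

**Step 9**
Reactants: 15 (2Z,7R)-3,7-bis{[(tert-butyldimethylsilyl)oxy]methyl}-9,9-dimethoxynon-2-en-1-ol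
Product: 16 (2Z,7R)-3,7-bis{[(tert-butyldimethylsilyl)oxy]methyl}-9,9-dimethoxynon-2-enal
Conditions: MnO2, CH2Cl2, rt
Reagents that add atoms: none
Why: Chemoselective allylic oxidation with MnO2 under neutral conditions keeps the Z geometry.

**Step 10**
Reactants: 16 (2Z,7R)-3,7-bis{[(tert-butyldimethylsilyl)oxy]methyl}-9,9-dimethoxynon-2-enal; 17 1-methoxy-4-[(prop-2-yn-1-yloxy)methyl]benzene
Product: 19 (4S,5Z,10R)-6,10-bis{[(tert-butyldimethylsilyl)oxy]methyl}-12,12-dimethoxy-1-[(4-methoxybenzyl)oxy]dodec-5-en-2-yn-4-ol, via methylzinc alkynylide 18 (not isolated)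
Conditions: (R,R)-ProPhenol (20 mol%), Ph3P=O (40 mol%), Me2Zn (3 equiv), 17 (3 equiv), toluene, 0 to 4 °C
Reagents that add atoms: none
Why: Zn-ProPhenol catalytic asymmetric alkynylation of the enal: the chiral dinuclear zinc complex delivers the alkynyl group to the Re face and sets C6 (S).

**Step 11**
Reactants: 19 (4S,5Z,10R)-6,10-bis{[(tert-butyldimethylsilyl)oxy]methyl}-12,12-dimethoxy-1-[(4-methoxybenzyl)oxy]dodec-5-en-2-yn-4-ol
Product: 21 (2Z,4S,5Z,10R)-6,10-bis{[(tert-butyldimethylsilyl)oxy]methyl}-2-iodo-12,12-dimethoxy-1-[(4-methoxybenzyl)oxy]dodeca-2,5-dien-4-ol, via cyclic vinylalanate 20 (not isolated)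
Conditions: NaAlH2(OCH2CH2OMe)2, THF, 0 °C; then I2, −78 to 0 °C
Reagents that add atoms: iodine II
Why: Hydroxyl-directed trans-hydroalumination (hydride to the proximal alkyne carbon, aluminium on the distal one in a five-membered chelate) and iodinolysis with retention give the (Z)-iodoalkenol with iodine cis to the carbinol.

**Step 12**
Reactants: 21 (2Z,4S,5Z,10R)-6,10-bis{[(tert-butyldimethylsilyl)oxy]methyl}-2-iodo-12,12-dimethoxy-1-[(4-methoxybenzyl)oxy]dodeca-2,5-dien-4-ol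
Product: 22 (5S)-5-[(1Z,6R)-2,6-bis{[(tert-butyldimethylsilyl)oxy]methyl}-8,8-dimethoxyoct-1-en-1-yl]-3-{[(4-methoxybenzyl)oxy]methyl}furan-2(5H)-one
Conditions: PdCl2(PPh3)2 (5 mol%), CO (1 atm), K2CO3, THF, 25 °C
Reagents that add atoms: carbon monoxide [C-]#[O+]
Why: Palladium-catalysed carbonylative lactonisation (oxidative addition of zerovalent palladium, CO insertion, intramolecular alkoxide capture) closes the butenolide with retention of the C6 configuration and of both alkene geometries.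

**Step 13**
Reactants: 22 (5S)-5-[(1Z,6R)-2,6-bis{[(tert-butyldimethylsilyl)oxy]methyl}-8,8-dimethoxyoct-1-en-1-yl]-3-{[(4-methoxybenzyl)oxy]methyl}furan-2(5H)-one
Product: 23 (5S)-5-[(1Z,6R)-2,6-bis{[(tert-butyldimethylsilyl)oxy]methyl}-8,8-dimethoxyoct-1-en-1-yl]-3-(hydroxymethyl)furan-2(5H)-one
Conditions: DDQ, CH2Cl2/aq. pH 7 buffer, 0 °C
Reagents that add atoms: none
Why: Oxidative PMB removal (benzylic hydride abstraction by DDQ, then hydrolysis) under buffered conditions that spare silyl ethers, acetal and butenolide.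

**Step 14**
Reactants: 23 (5S)-5-[(1Z,6R)-2,6-bis{[(tert-butyldimethylsilyl)oxy]methyl}-8,8-dimethoxyoct-1-en-1-yl]-3-(hydroxymethyl)furan-2(5H)-one
Product: 24 (5S)-3-(bromomethyl)-5-[(1Z,6R)-2,6-bis{[(tert-butyldimethylsilyl)oxy]methyl}-8,8-dimethoxyoct-1-en-1-yl]furan-2(5H)-one
Conditions: NBS, Me2S, CH2Cl2, −20 to 0 °C
Reagents that add atoms: N-bromosuccinimide O=C1CCC(=O)N1Br
Why: Corey–Kim bromination: the alkoxysulfonium salt of the allylic alcohol is displaced by bromide under neutral, phosphine-free conditions.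

**Step 15**
Reactants: 24 (5S)-3-(bromomethyl)-5-[(1Z,6R)-2,6-bis{[(tert-butyldimethylsilyl)oxy]methyl}-8,8-dimethoxyoct-1-en-1-yl]furan-2(5H)-one
Product: 25 (3R,7Z)-8-[(2S)-4-(bromomethyl)-5-oxo-2,5-dihydrofuran-2-yl]-3,7-bis{[(tert-butyldimethylsilyl)oxy]methyl}oct-7-enal
Conditions: 10% aq. oxalic acid on SiO2, CH2Cl2, rt
Reagents that add atoms: water O
Why: Mild heterogeneous acid hydrolysis of the dimethyl acetal leaves the primary TBS ethers, the allylic bromide and the lactone intact.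

**Step 16**
Reactants: 25 (3R,7Z)-8-[(2S)-4-(bromomethyl)-5-oxo-2,5-dihydrofuran-2-yl]-3,7-bis{[(tert-butyldimethylsilyl)oxy]methyl}oct-7-enal
Product: 27 (3aS,4R,6R,10Z,11aS)-6,10-bis{[(tert-butyldimethylsilyl)oxy]methyl}-4-hydroxy-3-methylidene-3a,4,5,6,7,8,9,11a-octahydrocyclodeca[b]furan-2(3H)-one, via allylchromium dichloride 26 (not isolated)
Conditions: CrCl2 (6 equiv), degassed DMF, 25 °C, 25 added by syringe pump over 12 h (final 0.002 M)
Reagents that add atoms: none
Why: Proposed new method: intramolecular Nozaki–Hiyama-type (Barbier) allylation in which two CrCl2 reduce the allylic bromide to a σ-allyl trivalent-chromium species (its in-plane C6–O bond cannot align with the allyl π system, so vinylogous β-elimination is slow) that adds through C7 to the tethered aldehyde in a six-membered chair transition state; attack anti to the C6 alkenyl group gives the trans ring fusion (C7 S), and the ring-locked E-type allyl geometry with the aldehyde chain equatorial gives the anti C7/C8 relationship (C8 R); the closest known reactions are intermolecular Zn-, In- or CrCl2-mediated Barbier allylations of 5-substituted 3-(bromomethyl)furan-2(5H)-ones (trans, anti products) and CrCl2 macrocyclisations of 2-(bromomethyl)acrylates that close germacranolide ten-membered rings.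

**Step 17**
Reactants: 27 (3aS,4R,6R,10Z,11aS)-6,10-bis{[(tert-butyldimethylsilyl)oxy]methyl}-4-hydroxy-3-methylidene-3a,4,5,6,7,8,9,11a-octahydrocyclodeca[b]furan-2(3H)-one
Product: 28 (3aS,4R,6R,10Z,11aS)-6,10-bis{[(tert-butyldimethylsilyl)oxy]methyl}-3-methylidene-2-oxo-2,3,3a,4,5,6,7,8,9,11a-decahydrocyclodeca[b]furan-4-yl 2-methylprop-2-enoate
Conditions: methacrylic anhydride, Et3N, DMAP (cat.), CH2Cl2, 0 °C to rt
Reagents that add atoms: methacrylic anhydride CC(=C)C(=O)OC(=O)C(C)=C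
Why: DMAP-catalysed acylation of the only free hydroxyl, the secondary C8 alcohol, with retention.

**Step 18**
Reactants: 28 (3aS,4R,6R,10Z,11aS)-6,10-bis{[(tert-butyldimethylsilyl)oxy]methyl}-3-methylidene-2-oxo-2,3,3a,4,5,6,7,8,9,11a-decahydrocyclodeca[b]furan-4-yl 2-methylprop-2-enoate
Product: 29 (3aS,4R,6R,10Z,11aS)-6,10-bis(hydroxymethyl)-3-methylidene-2-oxo-2,3,3a,4,5,6,7,8,9,11a-decahydrocyclodeca[b]furan-4-yl 2-methylprop-2-enoate
Conditions: HF·pyridine, pyridine/THF, 0 °C to rt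
Reagents that add atoms: none
Why: Fluoride cleavage of both primary TBS ethers under buffered acidic conditions that neither add to the two acrylate units nor move the ester.

**Compound list**
1 | methyl 4,4-dimethoxybutanoate | COC(=O)CCC(OC)OC | starting material
2 | lithium 4,4-dimethoxybutanoate | [Li+].[O-]C(=O)CCC(OC)OC | intermediate
3 | (4R)-4-benzyl-1,3-oxazolidin-2-one | O=C1N[C@H](Cc2ccccc2)CO1 | starting material
4 | 4,4-dimethoxybutanoic pivalic anhydride | COC(OC)CCC(=O)OC(=O)C(C)(C)C | intermediate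
5 | (4R)-4-benzyl-3-(4,4-dimethoxybutanoyl)-1,3-oxazolidin-2-one | COC(OC)CCC(=O)N1[C@H](Cc2ccccc2)COC1=O | intermediate
6 | sodium (Z)-enolate of 5 | [Na+].[O-]/C(=C\CC(OC)OC)N1[C@H](Cc2ccccc2)COC1=O | intermediate
7 | (4R)-4-benzyl-3-[(2R)-2-(2,2-dimethoxyethyl)pent-4-enoyl]-1,3-oxazolidin-2-one | C=CC[C@H](CC(OC)OC)C(=O)N1[C@H](Cc2ccccc2)COC1=O | intermediate
8 | (2R)-2-(2,2-dimethoxyethyl)pent-4-en-1-ol | C=CC[C@H](CC(OC)OC)CO | intermediate
9 | tert-butyl{[(2R)-2-(2,2-dimethoxyethyl)pent-4-en-1-yl]oxy}dimethylsilane | C=CC[C@H](CC(OC)OC)CO[Si](C)(C)C(C)(C)C | intermediate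
10 | tert-butyldimethyl(prop-2-yn-1-yloxy)silane | C#CCO[Si](C)(C)C(C)(C)C | starting material
11 | {3-[(tert-butyldimethylsilyl)oxy]prop-1-yn-1-yl}lithium | [Li]C#CCO[Si](C)(C)C(C)(C)C | intermediate
12 | methyl 4-[(tert-butyldimethylsilyl)oxy]but-2-ynoate | COC(=O)C#CCO[Si](C)(C)C(C)(C)C | intermediate
13 | 9-[(4R)-4-{[(tert-butyldimethylsilyl)oxy]methyl}-6,6-dimethoxyhexyl]-9-borabicyclo[3.3.1]nonane | COC(OC)C[C@H](CO[Si](C)(C)C(C)(C)C)CCCB1C2CCCC1CCC2 | intermediate
14 | methyl (2Z,7R)-3,7-bis{[(tert-butyldimethylsilyl)oxy]methyl}-9,9-dimethoxynon-2-enoate | COC(=O)/C=C(CO[Si](C)(C)C(C)(C)C)/CCC[C@@H](CO[Si](C)(C)C(C)(C)C)CC(OC)OC | intermediate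
15 | (2Z,7R)-3,7-bis{[(tert-butyldimethylsilyl)oxy]methyl}-9,9-dimethoxynon-2-en-1-ol | OC/C=C(CO[Si](C)(C)C(C)(C)C)/CCC[C@@H](CO[Si](C)(C)C(C)(C)C)CC(OC)OC | intermediate
16 | (2Z,7R)-3,7-bis{[(tert-butyldimethylsilyl)oxy]methyl}-9,9-dimethoxynon-2-enal | O=C/C=C(CO[Si](C)(C)C(C)(C)C)/CCC[C@@H](CO[Si](C)(C)C(C)(C)C)CC(OC)OC | intermediate
17 | 1-methoxy-4-[(prop-2-yn-1-yloxy)methyl]benzene | C#CCOCc1ccc(OC)cc1 | starting material
18 | {3-[(4-methoxybenzyl)oxy]prop-1-yn-1-yl}(methyl)zinc | C[Zn]C#CCOCc1ccc(OC)cc1 | intermediate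
19 | (4S,5Z,10R)-6,10-bis{[(tert-butyldimethylsilyl)oxy]methyl}-12,12-dimethoxy-1-[(4-methoxybenzyl)oxy]dodec-5-en-2-yn-4-ol | COc1ccc(COCC#C[C@@H](O)/C=C(CO[Si](C)(C)C(C)(C)C)/CCC[C@@H](CO[Si](C)(C)C(C)(C)C)CC(OC)OC)cc1 | intermediate
20 | sodium cyclic vinylalanate of 19 (five-membered O–Al–C=C–C chelate, aluminium on the carbon bearing CH2OPMB, two 2-methoxyethoxy ligands) | [Na+].COCCO[Al-]1(OCCOC)O[C@@H](/C=C(CO[Si](C)(C)C(C)(C)C)/CCC[C@@H](CO[Si](C)(C)C(C)(C)C)CC(OC)OC)C=C1COCc1ccc(OC)cc1 | intermediate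
21 | (2Z,4S,5Z,10R)-6,10-bis{[(tert-butyldimethylsilyl)oxy]methyl}-2-iodo-12,12-dimethoxy-1-[(4-methoxybenzyl)oxy]dodeca-2,5-dien-4-ol | COc1ccc(COC/C(I)=C/[C@@H](O)/C=C(CO[Si](C)(C)C(C)(C)C)/CCC[C@@H](CO[Si](C)(C)C(C)(C)C)CC(OC)OC)cc1 | intermediate
22 | (5S)-5-[(1Z,6R)-2,6-bis{[(tert-butyldimethylsilyl)oxy]methyl}-8,8-dimethoxyoct-1-en-1-yl]-3-{[(4-methoxybenzyl)oxy]methyl}furan-2(5H)-one | COc1ccc(COCC2=C[C@H](/C=C(CO[Si](C)(C)C(C)(C)C)/CCC[C@@H](CO[Si](C)(C)C(C)(C)C)CC(OC)OC)OC2=O)cc1 | intermediate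
23 | (5S)-5-[(1Z,6R)-2,6-bis{[(tert-butyldimethylsilyl)oxy]methyl}-8,8-dimethoxyoct-1-en-1-yl]-3-(hydroxymethyl)furan-2(5H)-one | OCC1=C[C@H](/C=C(CO[Si](C)(C)C(C)(C)C)/CCC[C@@H](CO[Si](C)(C)C(C)(C)C)CC(OC)OC)OC1=O | intermediate
24 | (5S)-3-(bromomethyl)-5-[(1Z,6R)-2,6-bis{[(tert-butyldimethylsilyl)oxy]methyl}-8,8-dimethoxyoct-1-en-1-yl]furan-2(5H)-one | BrCC1=C[C@H](/C=C(CO[Si](C)(C)C(C)(C)C)/CCC[C@@H](CO[Si](C)(C)C(C)(C)C)CC(OC)OC)OC1=O | intermediate
25 | (3R,7Z)-8-[(2S)-4-(bromomethyl)-5-oxo-2,5-dihydrofuran-2-yl]-3,7-bis{[(tert-butyldimethylsilyl)oxy]methyl}oct-7-enal | BrCC1=C[C@H](/C=C(CO[Si](C)(C)C(C)(C)C)/CCC[C@@H](CO[Si](C)(C)C(C)(C)C)CC=O)OC1=O | intermediate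
26 | allylchromium dichloride from 25 (CrCl2 unit in place of bromine, DMF-solvated) | Cl[Cr](Cl)CC1=C[C@H](/C=C(CO[Si](C)(C)C(C)(C)C)/CCC[C@@H](CO[Si](C)(C)C(C)(C)C)CC=O)OC1=O | intermediate
27 | (3aS,4R,6R,10Z,11aS)-6,10-bis{[(tert-butyldimethylsilyl)oxy]methyl}-4-hydroxy-3-methylidene-3a,4,5,6,7,8,9,11a-octahydrocyclodeca[b]furan-2(3H)-one | O[C@@H]1C[C@H](CO[Si](C)(C)C(C)(C)C)CCC/C(CO[Si](C)(C)C(C)(C)C)=C/[C@@H]2OC(=O)C(=C)[C@H]21 | intermediate
28 | (3aS,4R,6R,10Z,11aS)-6,10-bis{[(tert-butyldimethylsilyl)oxy]methyl}-3-methylidene-2-oxo-2,3,3a,4,5,6,7,8,9,11a-decahydrocyclodeca[b]furan-4-yl 2-methylprop-2-enoate | C=C(C)C(=O)O[C@@H]1C[C@H](CO[Si](C)(C)C(C)(C)C)CCC/C(CO[Si](C)(C)C(C)(C)C)=C/[C@@H]2OC(=O)C(=C)[C@H]21 | intermediate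
29 | (3aS,4R,6R,10Z,11aS)-6,10-bis(hydroxymethyl)-3-methylidene-2-oxo-2,3,3a,4,5,6,7,8,9,11a-decahydrocyclodeca[b]furan-4-yl 2-methylprop-2-enoate | C=C(C)C(=O)O[C@@H]1C[C@H](CO)CCC/C(CO)=C/[C@@H]2OC(=O)C(=C)[C@H]21 | target

**Totals**
Total step count: 18 (17 in the main line plus step 6 for ynoate 12).
Longest linear sequence: 17 steps (1 to 29 through steps 1–5 and 7–18).

**Steps most likely to fail**

Step 16 (macrocyclisation). Ring closure competes with oligomerisation and protonation of the allylchromium, and the sense at C8 rests on a chair model in which the aldehyde chain is equatorial. The fallback sets out from 25 and comes back at 28. If the closure runs through the chair with the aldehyde chain axial, it delivers the C8 epimer (3aS,4S,6R,10Z,11aS)-6,10-bis{[(tert-butyldimethylsilyl)oxy]methyl}-4-hydroxy-3-methylidene-3a,4,5,6,7,8,9,11a-octahydrocyclodeca[b]furan-2(3H)-one F1. The C8 centre is then set by substitution instead of by the addition: Mitsunobu esterification of F1 with methacrylic acid (PPh3, DIAD, toluene, 0 °C) installs the methacrylate with inversion and gives 28 directly. Any 27 in the mixture is acylated as in step 17, so both epimers converge on 28. This fallback does not rescue a failure to cyclise at all.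

Step 12 (carbonylative lactonisation). The product is a γ-alkenyl butenolide whose doubly allylic C6–H is acidic and whose allylic C6–O bond can be ionised by zerovalent palladium, so K2CO3 and the catalyst may erode the C6 configuration. The fallback sets out from 19 and comes back at 24, building the butenolide by ring-closing metathesis under neutral conditions. The vinylalanate 20 formed from 19 as in step 11 is quenched with water instead of iodine, giving (2E,4R,5Z,10R)-6,10-bis{[(tert-butyldimethylsilyl)oxy]methyl}-12,12-dimethoxy-1-[(4-methoxybenzyl)oxy]dodeca-2,5-dien-4-ol F2 (same spatial arrangement at C6; the descriptor changes by priority). Esterification with commercial 2-(bromomethyl)acrylic acid (diisopropylcarbodiimide, cat. DMAP, CH2Cl2, −20 °C) gives (2E,4R,5Z,10R)-6,10-bis{[(tert-butyldimethylsilyl)oxy]methyl}-12,12-dimethoxy-1-[(4-methoxybenzyl)oxy]dodeca-2,5-dien-4-yl 2-(bromomethyl)prop-2-enoate F3. Ring-closing metathesis with the second-generation Hoveyda–Grubbs catalyst (toluene, 80 °C) joins the acrylate to the disubstituted alkene, expels 4-methoxybenzyl allyl ether and gives bromide 24 directly, so steps 13 and 14 are skipped.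

Step 7 (copper-catalysed hydroalkylation). Transmetalation of the functionalised alkylborane may be slow, and any allenoate equilibration of the alkenylcopper would erode the alkene geometry. The fallback sets out from 9 (through the same borane 13) and comes back at 16, and lets a ring enforce the geometry. B-alkyl Suzuki–Miyaura coupling of 13 with commercial 4-bromofuran-2(5H)-one (PdCl2(dppf), K3PO4, DMF/THF/H2O, 50 °C) gives 4-[(4R)-4-{[(tert-butyldimethylsilyl)oxy]methyl}-6,6-dimethoxyhexyl]furan-2(5H)-one F4, in which C15 and C6 are cis by construction. Opening with Me(MeO)NH·HCl/Me3Al (CH2Cl2, 0 °C) gives (2Z,7R)-7-{[(tert-butyldimethylsilyl)oxy]methyl}-3-(hydroxymethyl)-N,9,9-trimethoxy-N-methylnon-2-enamide F5. Silylation (t-BuMe2SiCl, imidazole, DMF, 0 °C) gives (2Z,7R)-3,7-bis{[(tert-butyldimethylsilyl)oxy]methyl}-N,9,9-trimethoxy-N-methylnon-2-enamide F6, and i-Bu2AlH (THF, −78 °C) reduces it to enal 16, so steps 8 and 9 are not needed.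

**Further compounds**
F1 | step 16 | (3aS,4S,6R,10Z,11aS)-6,10-bis{[(tert-butyldimethylsilyl)oxy]methyl}-4-hydroxy-3-methylidene-3a,4,5,6,7,8,9,11a-octahydrocyclodeca[b]furan-2(3H)-one | O[C@H]1C[C@H](CO[Si](C)(C)C(C)(C)C)CCC/C(CO[Si](C)(C)C(C)(C)C)=C/[C@@H]2OC(=O)C(=C)[C@H]21
F2 | step 12 | (2E,4R,5Z,10R)-6,10-bis{[(tert-butyldimethylsilyl)oxy]methyl}-12,12-dimethoxy-1-[(4-methoxybenzyl)oxy]dodeca-2,5-dien-4-ol | COc1ccc(COC/C=C/[C@@H](O)/C=C(CO[Si](C)(C)C(C)(C)C)/CCC[C@@H](CO[Si](C)(C)C(C)(C)C)CC(OC)OC)cc1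
F3 | step 12 | (2E,4R,5Z,10R)-6,10-bis{[(tert-butyldimethylsilyl)oxy]methyl}-12,12-dimethoxy-1-[(4-methoxybenzyl)oxy]dodeca-2,5-dien-4-yl 2-(bromomethyl)prop-2-enoate | C=C(CBr)C(=O)O[C@H](/C=C/COCc1ccc(OC)cc1)/C=C(CO[Si](C)(C)C(C)(C)C)/CCC[C@@H](CO[Si](C)(C)C(C)(C)C)CC(OC)OC
F4 | step 7 | 4-[(4R)-4-{[(tert-butyldimethylsilyl)oxy]methyl}-6,6-dimethoxyhexyl]furan-2(5H)-one | O=C1C=C(CCC[C@@H](CO[Si](C)(C)C(C)(C)C)CC(OC)OC)CO1
F5 | step 7 | (2Z,7R)-7-{[(tert-butyldimethylsilyl)oxy]methyl}-3-(hydroxymethyl)-N,9,9-trimethoxy-N-methylnon-2-enamide | CON(C)C(=O)/C=C(CO)/CCC[C@@H](CO[Si](C)(C)C(C)(C)C)CC(OC)OC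
F6 | step 7 | (2Z,7R)-3,7-bis{[(tert-butyldimethylsilyl)oxy]methyl}-N,9,9-trimethoxy-N-methylnon-2-enamide | CON(C)C(=O)/C=C(CO[Si](C)(C)C(C)(C)C)/CCC[C@@H](CO[Si](C)(C)C(C)(C)C)CC(OC)OC
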